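**Plan**

1. Numbering: flavanone rings A (C5–C8), C (O1–C4) and B (C1'–C6'); ring D is the 2,2-dimethyl-2H-pyran fused at C4'–C5' (O, C2'', C3'', C4''). The retrosynthesis first removes three MOM ethers, then one olefin-metathesis event cuts three C=C bonds together: C3''=C4'' of ring D and the trisubstituted C=C of the C6 and C8 prenyl groups.
2. Enabling feature: C4'' sits on C5' of ring B directly beside the C4' oxygen, whose CMe2 carbon (C2'') carries C3''. Ring D therefore opens to an ortho pair of styrene and aryl 1,1-dimethylallyl ether, and each prenyl group opens to a C-allyl group, so all three isoprenoid alkenes descend from terminal vinyl groups.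
3. The C2–C1' bond is cut next, which gives a ring A/C chromone and a ring B boronic acid.
4. Forward order: ring A receives both allyl groups by a double aromatic Claisen rearrangement; ring C is closed as the chromone; ring B is dressed from 5-bromo-2,4-dihydroxybenzaldehyde (CHO to vinyl, OH to O–CMe2–CH=CH2, Br to B(OH)2); the halves are joined at C2; ring D is closed and both prenyl groups are completed in one pot; the MOM groups are removed.
5. Stereochemistry: C2 (S), the only stereocenter, is set by the chiral bisphosphine–rhodium catalyst in the conjugate arylation and is carried through neutral metathesis and mild acidolysis.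

Key step: step 11

Assumption: the (S)-configured biaryl bisphosphine is taken to deliver the aryl group to the chromone face that gives the (2S)-flavanone, by analogy with its known sense for 2-cyclohexenone; if a trial on the parent chromone shows the opposite sense, the (R)-ligand is used.

**Step 1**
Reactants: 1 2,4,6-trihydroxyacetophenone; 2 allyl bromide
Product: 3 1-[2,4-bis(allyloxy)-6-hydroxyphenyl]ethan-1-one
Conditions: allyl bromide (2.1 equiv in all), K2CO3 (2.2 equiv), acetone, 56 °C
Reagents that add atoms: allyl bromide (second equivalent), C=CCBr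
Why: Twofold Williamson O-allylation under carbonate conditions takes the two non-chelated phenols (O4, then one of the equivalent O2/O6), one molecule of allyl bromide being consumed per ether, and leaves the phenol that is hydrogen-bonded to the acetyl group untouched.

**Step 2**
Reactants: 3 1-[2,4-bis(allyloxy)-6-hydroxyphenyl]ethan-1-one
Product: 4 1-(3,5-diallyl-2,4,6-trihydroxyphenyl)ethan-1-one
Conditions: N,N-diethylaniline, 200 °C, sealed tube
Reagents that add atoms: none
Why: Double aromatic Claisen rearrangement ([3,3]-sigmatropic shift, then tautomerization) moves each O-allyl group to a free ring carbon, and because an unsubstituted allyl group gives the same C-allyl unit by the direct ortho path or by an ortho/Cope relay, every pathway converges on the 3,5-diallyl pattern that becomes C6 and C8 of ring A.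

**Step 3**
Reactants: 4 1-(3,5-diallyl-2,4,6-trihydroxyphenyl)ethan-1-one
Product: 5 1-[3,5-diallyl-2-hydroxy-4,6-bis(methoxymethoxy)phenyl]ethan-1-one
Conditions: MOMCl (2.2 equiv), i-Pr2NEt, CH2Cl2, 0 °C to rt
Reagents that add atoms: chloromethyl methyl ether (2 equiv), COCCl
Why: MOM ether formation takes O4 and one of the two equivalent chelated phenols, while the last phenol stays locked in the hydrogen bond to the ketone and is kept free for the closure of ring C.

**Step 4**
Reactants: 5 1-[3,5-diallyl-2-hydroxy-4,6-bis(methoxymethoxy)phenyl]ethan-1-one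
Product: 7 6,8-diallyl-5,7-bis(methoxymethoxy)-4H-chromen-4-one, via enaminone 6 (not isolated)
Conditions: DMF-DMA, toluene, 90 °C; concentrate; then AcOH, CH2Cl2, 40 °C
Reagents that add atoms: N,N-dimethylformamide dimethyl acetal, COC(OC)N(C)C
Why: In the enaminone route to chromones the methyl ketone condenses with the formamide acetal to a vinylogous amide, and weak-acid-promoted intramolecular oxa-Michael addition of the free phenol followed by loss of dimethylamine closes ring C without cleaving the MOM ethers.

**Step 5**
Reactants: 8 5-bromo-2,4-dihydroxybenzaldehyde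
Product: 9 5-bromo-2-hydroxy-4-(methoxymethoxy)benzaldehyde
Conditions: MOMCl (1.05 equiv), K2CO3, acetone, 0 °C to rt
Reagents that add atoms: chloromethyl methyl ether, COCCl
Why: Selective MOM protection occurs at the 4-OH, which is para to the formyl group, ortho to bromine, more acidic and not chelated, whereas the 2-OH is held in a hydrogen bond to the aldehyde.

**Step 6**
Reactants: 9 5-bromo-2-hydroxy-4-(methoxymethoxy)benzaldehyde
Product: 10 4-bromo-5-(methoxymethoxy)-2-vinylphenol
Conditions: Ph3PCH3Br (2.5 equiv), KOtBu (2.4 equiv), THF, 0 °C to rt; used promptly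
Reagents that add atoms: methyltriphenylphosphonium bromide, C[P+](c1ccccc1)(c1ccccc1)c1ccccc1.[Br-]
Why: Wittig methylenation of a salicylaldehyde with excess ylide (the first equivalent of base forms the phenoxide) converts the formyl group into the vinyl group whose internal carbon becomes C4'' of ring D.

**Step 7**
Reactants: 11 2-methylbut-3-en-2-ol
Product: 12 tert-butyl 2-methylbut-3-en-2-yl carbonate
Conditions: n-BuLi (1.0 equiv), THF, 0 °C; then Boc2O, 0 °C to rt; H2O
Reagents that add atoms: di-tert-butyl dicarbonate, CC(C)(C)OC(=O)OC(=O)OC(C)(C)C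
Why: Acylation of the lithium alkoxide of the tertiary allylic alcohol with Boc2O gives the mixed carbonate that serves as the ionizable partner for the next step.

**Step 8**
Reactants: 10 4-bromo-5-(methoxymethoxy)-2-vinylphenol; 12 tert-butyl 2-methylbut-3-en-2-yl carbonate
Product: 13 1-bromo-2-(methoxymethoxy)-4-[(2-methylbut-3-en-2-yl)oxy]-5-vinylbenzene
Conditions: Pd(PPh3)4 (3 mol%), 12 (1.5 equiv), THF, 0 °C
Reagents that add atoms: none
Why: In this Tsuji–Trost O-allylation, zerovalent palladium ionizes the carbonate to a 1,1-dimethyl-π-allyl complex with loss of CO2, the tert-butoxide formed frees the phenoxide, and the phenoxide attacks the more substituted allyl terminus under kinetic control at 0 °C to give the tertiary ether, while the electron-rich aryl bromide does not undergo oxidative addition at this temperature.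

**Step 9**
Reactants: 13 1-bromo-2-(methoxymethoxy)-4-[(2-methylbut-3-en-2-yl)oxy]-5-vinylbenzene
Product: 15 {2-(methoxymethoxy)-4-[(2-methylbut-3-en-2-yl)oxy]-5-vinylphenyl}boronic acid, via aryllithium 14 (not isolated)
Conditions: n-BuLi (1.05 equiv), THF, −78 °C; B(OiPr)3, −78 to 0 °C; then H2O (pH 7); used crude
Reagents that add atoms: triisopropyl borate, CC(C)OB(OC(C)C)OC(C)C; water, O
Why: Bromine–lithium exchange, which at −78 °C is faster than addition of butyllithium to the styrene and is assisted by the ortho MOM oxygen, followed by borate trapping and neutral hydrolysis places boron on the carbon that becomes C1'.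

**Step 10**
Reactants: 7 6,8-diallyl-5,7-bis(methoxymethoxy)-4H-chromen-4-one; 15 {2-(methoxymethoxy)-4-[(2-methylbut-3-en-2-yl)oxy]-5-vinylphenyl}boronic acid
Product: 16 (2S)-6,8-diallyl-5,7-bis(methoxymethoxy)-2-{2-(methoxymethoxy)-4-[(2-methylbut-3-en-2-yl)oxy]-5-vinylphenyl}chroman-4-one
Conditions: [Rh(OH)(cod)]2 (1.5 mol%), (S)-MeO-F12-BIPHEP [(S)-2,2'-bis[bis(3,4,5-trifluorophenyl)phosphino]-6,6'-dimethoxy-1,1'-biphenyl] (3.3 mol%), 15 (2.5 equiv), toluene/H2O (20:1), 30 °C
Reagents that add atoms: none
Why: In this Hayashi–Miyaura asymmetric 1,4-addition to a chromone, transmetalation gives an arylrhodium species that inserts the C2=C3 bond with the aryl group delivered to the enantioface selected by the (S)-bisphosphine, and base-free hydrolysis of the oxa-π-allyl rhodium intermediate releases the (2S)-flavanone without retro-oxa-Michael opening of ring C.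

**Step 11**
Reactants: 16 (2S)-6,8-diallyl-5,7-bis(methoxymethoxy)-2-{2-(methoxymethoxy)-4-[(2-methylbut-3-en-2-yl)oxy]-5-vinylphenyl}chroman-4-one; 17 2-methyl-2-butene
Product: 19 (2S)-5,7-bis(methoxymethoxy)-2-[7-(methoxymethoxy)-2,2-dimethyl-2H-chromen-6-yl]-6,8-bis(3-methylbut-2-en-1-yl)chroman-4-one, via ring-closed diallyl flavanone 18 (not isolated)
Conditions: second-generation Grubbs catalyst (H2IMes)(PCy3)Cl2Ru=CHPh (5 mol%), 1,4-benzoquinone (10 mol%), CH2Cl2 (5 mM), 40 °C; then 2-methyl-2-butene (large excess) and more catalyst (5 mol%), 40 °C, sealed vessel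
Reagents that add atoms: 2-methyl-2-butene (second equivalent), CC=C(C)C
Why: A ruthenium alkylidene loads onto the ring B styrene and, through a ruthenacyclobutane ([2+2]/retro-[2+2], Chauvin mechanism), joins the styrenyl CH to the internal CH of the O–CMe2–CH=CH2 group with loss of ethylene, which closes ring D; the same carbene pool then exchanges the =CH2 termini of the C6 and C8 allyl groups for =CMe2, one molecule of 2-methyl-2-butene being consumed and one of propene lost per allyl group. The closest known reaction types are ring-closing metathesis of 2-vinylaryl 1,1-dimethylallyl ethers to 2,2-dimethyl-2H-chromenes and cross-metathesis of allylarenes with 2-methyl-2-butene to prenylarenes. Ring D closes as a six-membered ring by ring-closing metathesis, with the cis geometry of the new endocyclic C=C enforced by ring size and the closure favored by the gem-dimethyl group. No stereocenter is formed, and C2 is not touched because the medium is neutral and aprotic. The step needs chemoselectivity among four terminal alkenes: the styrene and the 1,1-dimethylallyl ether are ortho to each other on ring B, so their union is intramolecular and fast, whereas the two allyl groups are meta to each other on ring A and too far from ring B to close an unstrained ring, so they can only react with the added olefin. Running the ring closure first at high dilution and adding 2-methyl-2-butene afterwards keeps the styrene from being capped, while the large excess of the trisubstituted olefin and the benzoquinone drive both cross-metatheses, return any allyl–allyl dimers to product, and suppress allyl-to-propenyl isomerization and ethenolysis of the prenyl groups.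

**Step 12**
Reactants: 19 (2S)-5,7-bis(methoxymethoxy)-2-[7-(methoxymethoxy)-2,2-dimethyl-2H-chromen-6-yl]-6,8-bis(3-methylbut-2-en-1-yl)chroman-4-one
Product: 20 euchrenone a3
Conditions: HCl (3 M aq.)/MeOH (1:5), 40 °C
Reagents that add atoms: none
Why: Acid-catalysed acetal exchange with methanol removes the three MOM groups as dimethoxymethane under conditions intended to be mild enough for the chromene, the prenyl groups and the C2 stereocenter, which takes no part in the reaction.

**Compound list**

1 | 2,4,6-trihydroxyacetophenone | CC(=O)c1c(O)cc(O)cc1O | starting material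
2 | allyl bromide | C=CCBr | starting material
3 | 1-[2,4-bis(allyloxy)-6-hydroxyphenyl]ethan-1-one | CC(=O)c1c(O)cc(OCC=C)cc1OCC=C | intermediate
4 | 1-(3,5-diallyl-2,4,6-trihydroxyphenyl)ethan-1-one | CC(=O)c1c(O)c(CC=C)c(O)c(CC=C)c1O | intermediate
5 | 1-[3,5-diallyl-2-hydroxy-4,6-bis(methoxymethoxy)phenyl]ethan-1-one | CC(=O)c1c(O)c(CC=C)c(OCOC)c(CC=C)c1OCOC | intermediate
6 | (E)-1-[3,5-diallyl-2-hydroxy-4,6-bis(methoxymethoxy)phenyl]-3-(dimethylamino)prop-2-en-1-one | CN(C)/C=C/C(=O)c1c(O)c(CC=C)c(OCOC)c(CC=C)c1OCOC | intermediate
7 | 6,8-diallyl-5,7-bis(methoxymethoxy)-4H-chromen-4-one | O=c1ccoc2c(CC=C)c(OCOC)c(CC=C)c(OCOC)c12 | intermediate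
8 | 5-bromo-2,4-dihydroxybenzaldehyde | O=Cc1cc(Br)c(O)cc1O | starting material
9 | 5-bromo-2-hydroxy-4-(methoxymethoxy)benzaldehyde | O=Cc1cc(Br)c(OCOC)cc1O | intermediate
10 | 4-bromo-5-(methoxymethoxy)-2-vinylphenol | C=Cc1cc(Br)c(OCOC)cc1O | intermediate
11 | 2-methylbut-3-en-2-ol | C=CC(C)(C)O | starting material
12 | tert-butyl 2-methylbut-3-en-2-yl carbonate | C=CC(C)(C)OC(=O)OC(C)(C)C | intermediate
13 | 1-bromo-2-(methoxymethoxy)-4-[(2-methylbut-3-en-2-yl)oxy]-5-vinylbenzene | C=Cc1cc(Br)c(OCOC)cc1OC(C)(C)C=C | intermediate
14 | {2-(methoxymethoxy)-4-[(2-methylbut-3-en-2-yl)oxy]-5-vinylphenyl}lithium | [Li]c1cc(C=C)c(OC(C)(C)C=C)cc1OCOC | intermediate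
15 | {2-(methoxymethoxy)-4-[(2-methylbut-3-en-2-yl)oxy]-5-vinylphenyl}boronic acid | C=Cc1cc(B(O)O)c(OCOC)cc1OC(C)(C)C=C | intermediate
16 | (2S)-6,8-diallyl-5,7-bis(methoxymethoxy)-2-{2-(methoxymethoxy)-4-[(2-methylbut-3-en-2-yl)oxy]-5-vinylphenyl}chroman-4-one | C=CCc1c(OCOC)c(CC=C)c2c(c1OCOC)C(=O)C[C@@H](c1cc(C=C)c(OC(C)(C)C=C)cc1OCOC)O2 | intermediate
17 | 2-methyl-2-butene | CC=C(C)C | starting material
18 | (2S)-6,8-diallyl-5,7-bis(methoxymethoxy)-2-[7-(methoxymethoxy)-2,2-dimethyl-2H-chromen-6-yl]chroman-4-one | C=CCc1c(OCOC)c(CC=C)c2c(c1OCOC)C(=O)C[C@@H](c1cc3c(cc1OCOC)OC(C)(C)C=C3)O2 | intermediate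
19 | (2S)-5,7-bis(methoxymethoxy)-2-[7-(methoxymethoxy)-2,2-dimethyl-2H-chromen-6-yl]-6,8-bis(3-methylbut-2-en-1-yl)chroman-4-one | CC(C)=CCc1c(OCOC)c(CC=C(C)C)c2c(c1OCOC)C(=O)C[C@@H](c1cc3c(cc1OCOC)OC(C)(C)C=C3)O2 | intermediate
20 | euchrenone a3, (2S)-5,7-dihydroxy-2-(7-hydroxy-2,2-dimethyl-2H-chromen-6-yl)-6,8-bis(3-methylbut-2-en-1-yl)chroman-4-one | CC(C)=CCc1c(O)c(CC=C(C)C)c2c(c1O)C(=O)C[C@@H](c1cc3c(cc1O)OC(C)(C)C=C3)O2 | target

**Total step count:** 12
**Longest linear sequence:** 7 steps (steps 1–4, 10–12, or steps 5, 6, 8–12)

**Steps most likely to fail**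

Step 10. The hindered ortho-alkoxy arylrhodium may insert into the electron-rich chromone too slowly, so that protodeboronation of the boronic acid wins; rhodium hydrides may isomerize the allyl groups; or facial selectivity may be insufficient. The fallback replaces the catalytic arylation by the chalcone route with kinetic resolution. It sets out from 13 and 5. The aryllithium 14, generated from 13 as in step 9, is quenched with DMF to give 2-(methoxymethoxy)-4-[(2-methylbut-3-en-2-yl)oxy]-5-vinylbenzaldehyde F1. Claisen–Schmidt condensation of F1 with acetophenone 5 (KOH, EtOH, rt) gives the 2'-hydroxychalcone F2, and oxa-Michael cyclization (NaOAc, EtOH, 60 °C) gives the racemic flavanone F3. Asymmetric transfer hydrogenation with [RuCl(p-cymene)((R,R)-TsDPEN)] and HCO2H/Et3N in EtOAc at rt, run to slightly beyond half conversion, should reduce the (2R) enantiomer to the cis-(2R,4R)-flavan-4-ol F4. The unreduced (2S)-flavanone is separated by chromatography, and the route is rejoined at 16.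

Step 11. The ring B termini may be capped or isomerized before ring closure, the double cross-metathesis may stop at mono-prenyl or give crotyl products, or intermolecular oligomerization may compete. The fallback separates the events and sets out from 13. Ring-closing metathesis of 13 alone (second-generation Grubbs catalyst, CH2Cl2, 40 °C), where only the two ring B olefins are present, gives 6-bromo-7-(methoxymethoxy)-2,2-dimethyl-2H-chromene F5. Bromine–lithium exchange (n-BuLi, THF, −78 °C) gives the chromenyllithium F6, which is trapped with B(OiPr)3 and hydrolysed to the chromenylboronic acid F7. Rhodium-catalysed addition of F7 to chromone 7 under the conditions of step 10 gives 18 as an isolated compound. Cross-metathesis of its two allyl groups with 17 alone then returns to the route at 19.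

Step 12. Protic acid may open ring C at the doubly oxygen-activated benzylic C2–O1 bond with loss of optical purity, or protonate the chromene and prenyl olefins so that they cyclize onto neighbouring phenols. The fallback exchanges the acetals for silyl ethers and cleaves those with buffered fluoride; it sets out from 19. Treatment with TESOTf and 2,2'-bipyridyl (CH2Cl2, 0 °C), followed by aqueous work-up, should convert the three aryl MOM ethers into the tris(triethylsilyl) ether F8. Tetrabutylammonium fluoride buffered with acetic acid (THF, 0 °C) then frees the phenols under near-neutral conditions and arrives at 20.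

**Further compounds**

F1 | step 10 | 2-(methoxymethoxy)-4-[(2-methylbut-3-en-2-yl)oxy]-5-vinylbenzaldehyde | O=Cc1cc(C=C)c(OC(C)(C)C=C)cc1OCOC
F2 | step 10 | (E)-1-[3,5-diallyl-2-hydroxy-4,6-bis(methoxymethoxy)phenyl]-3-{2-(methoxymethoxy)-4-[(2-methylbut-3-en-2-yl)oxy]-5-vinylphenyl}prop-2-en-1-one | C=CCc1c(O)c(C(=O)/C=C/c2cc(C=C)c(OC(C)(C)C=C)cc2OCOC)c(OCOC)c(CC=C)c1OCOC
F3 | step 10 | racemic 6,8-diallyl-5,7-bis(methoxymethoxy)-2-{2-(methoxymethoxy)-4-[(2-methylbut-3-en-2-yl)oxy]-5-vinylphenyl}chroman-4-one | C=CCc1c(OCOC)c(CC=C)c2c(c1OCOC)C(=O)CC(c1cc(C=C)c(OC(C)(C)C=C)cc1OCOC)O2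
F4 | step 10 | (2R,4R)-6,8-diallyl-5,7-bis(methoxymethoxy)-2-{2-(methoxymethoxy)-4-[(2-methylbut-3-en-2-yl)oxy]-5-vinylphenyl}chroman-4-ol | C=CCc1c(OCOC)c(CC=C)c2c(c1OCOC)[C@H](O)C[C@H](c1cc(C=C)c(OC(C)(C)C=C)cc1OCOC)O2
F5 | step 11 | 6-bromo-7-(methoxymethoxy)-2,2-dimethyl-2H-chromene | CC1(C)C=Cc2cc(Br)c(OCOC)cc2O1
F6 | step 11 | [7-(methoxymethoxy)-2,2-dimethyl-2H-chromen-6-yl]lithium | [Li]c1cc2c(cc1OCOC)OC(C)(C)C=C2
F7 | step 11 | [7-(methoxymethoxy)-2,2-dimethyl-2H-chromen-6-yl]boronic acid | CC1(C)C=Cc2cc(B(O)O)c(OCOC)cc2O1
F8 | step 12 | (2S)-2-[2,2-dimethyl-7-(triethylsilyloxy)-2H-chromen-6-yl]-6,8-bis(3-methylbut-2-en-1-yl)-5,7-bis(triethylsilyloxy)chroman-4-one | CC(C)=CCc1c(O[Si](CC)(CC)CC)c(CC=C(C)C)c2c(c1O[Si](CC)(CC)CC)C(=O)C[C@@H](c1cc3c(cc1O[Si](CC)(CC)CC)OC(C)(C)C=C3)O2
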